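## Retrosynthetic overview

1. The last C–C bond made is C5'–C6', the midpoint of the unbranched decamethylene chain C1'–C10' that links C5 of the 1,2-dioxolane to the phenyl ring. It is formed by a mixed Kolbe electrolysis of two carboxylic acids (two primary radicals of like polarity, only CO2 and H2 are lost). Only an ester hydrolysis follows.
2. Enabling feature: both carbons of that bond are plain CH2 groups. They lie five methylenes from the ring oxygens O1/O2 on one side and from the phenyl ring on the other. The peroxide carbons C3 and C5 are quaternary, so the O1–O2 bond has no adjacent C–H and tolerates an oxidative coupling free of reductants and organometallics.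
3. The dioxolane acid comes from a C5-formyl-1,2-dioxolane by Wittig reaction with the (4-carboxybutyl) ylide and diimide reduction. The phenyl half is commercial 6-phenylhexanoic acid.
4. C3 is set by alkylating a 3-methoxy-1,2-dioxolane (peroxycarbenium ion) with a ketene silyl acetal, anti to a bulky C5-CH2OTBDPS arm. C5 is set by 5-exo-tet opening, with inversion, of a chiral 2,2-disubstituted epoxide by a hydroperoxy ketal made by ozonolysis in methanol.
5. Ring order: the 1,2-dioxolane is the only ring built (step 3). The epoxide that precedes it comes from (R)-2-methylglycidol and isopropenylmagnesium bromide. The phenyl ring is bought.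

Key step: step 10

Remark on locants: the ring is O1–O2–C3–C4–C5 (C3 bears the acetic acid arm, C5 the long chain) and the chain is C1'–C10' counted from C5. These locants are kept for all intermediates, so some names deviate from strict IUPAC numbering.

## Route

Step 1
Reactants: 1 (R)-2-methylglycidol
Product: 2 [(2S)-2-methyloxiran-2-yl]methyl 4-methylbenzenesulfonate
Conditions: TsCl, Et3N, DMAP (cat.), CH2Cl2, 0 °C
Reagents that add atoms: p-toluenesulfonyl chloride, Cc1ccc(cc1)S(Cl)(=O)=O
Why: Sulfonylation of the primary alcohol, in which no bond to the stereocentre is touched (the descriptor changes from R to S only through the CIP priorities).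

Step 2
Reactants: 2 [(2S)-2-methyloxiran-2-yl]methyl 4-methylbenzenesulfonate; 3 isopropenylmagnesium bromide
Product: 5 (2S)-2-methyl-2-(2-methylprop-2-en-1-yl)oxirane, via hydroxy tosylate 4 (not isolated)
Conditions: CuI (10 mol %), THF, −40 °C; aq NH4Cl; crude 4, K2CO3, MeOH, rt
Reagents that add atoms: none
Why: Copper-catalysed Grignard opening of the 2,2-disubstituted epoxide at its free CH2 terminus (the neopentylic tosylate is inert at −40 °C) is followed by Williamson-type 3-exo-tet closure of the tertiary alkoxide onto the tosylate; the C–O bond at the stereocentre is never broken, so its configuration is carried over.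

Step 3
Reactants: 5 (2S)-2-methyl-2-(2-methylprop-2-en-1-yl)oxirane
Product: 7 [(5R)-3-methoxy-3,5-dimethyl-1,2-dioxolan-5-yl]methanol (both C3 epimers), via methoxy hydroperoxide 6 (not isolated)
Conditions: O3, CH2Cl2, MeOH (5 equiv), −78 °C, O2 purge; then CSA (5 mol %), 0 °C → rt
Reagents that add atoms: ozone, [O-][O+]=O; methanol, CO
Why: Ozonolysis by the Criegee mechanism should cleave the 1,1-disubstituted alkene into formaldehyde and the more substituted carbonyl oxide, which methanol traps as the α-methoxy hydroperoxide 6; under acid catalysis its OOH group opens the epoxide 5-exo-tet at the tertiary carbon with inversion, which closes the 1,2-dioxolane and sets C5 from the stereocentre of 1, while the ketal carbon C3 forms as an inconsequential mixture.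

Step 4
Reactants: 7 [(5R)-3-methoxy-3,5-dimethyl-1,2-dioxolan-5-yl]methanol
Product: 8 tert-butyl{[(5R)-3-methoxy-3,5-dimethyl-1,2-dioxolan-5-yl]methoxy}diphenylsilane (both C3 epimers)
Conditions: TBDPSCl, imidazole, DMF, rt
Reagents that add atoms: tert-butyl(chloro)diphenylsilane, CC(C)(C)[Si](Cl)(c1ccccc1)c1ccccc1
Why: Standard silylation of a primary alcohol; the TBDPS ether protects the hydroxyl group and makes the C5 arm much larger than the C5 methyl group for step 5.

Step 5
Reactants: 8 tert-butyl{[(5R)-3-methoxy-3,5-dimethyl-1,2-dioxolan-5-yl]methoxy}diphenylsilane; 9 1-(tert-butyldimethylsilyloxy)-1-methoxyethene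
Product: 10 methyl 2-[(3R,5R)-5-{[(tert-butyldiphenylsilyl)oxy]methyl}-3,5-dimethyl-1,2-dioxolan-3-yl]acetate
Conditions: 9 (2.5 equiv), TiCl4 (1.1 equiv), CH2Cl2, −78 °C; aq NaHCO3; chromatography
Reagents that add atoms: none
Why: Lewis-acid ionisation of either ketal epimer gives the same planar 1,2-dioxolan-3-ylium (peroxycarbenium) ion, which is trapped in a Mukaiyama-type alkylation; the ion should prefer the C5-envelope with the small C5 methyl pseudoaxial and the CH2OTBDPS arm pseudoequatorial, so inside attack should place the acetate arm cis to C5-CH3 and trans to the silyloxymethyl arm (3R), and the minor C3 epimer is removed by chromatography.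

Step 6
Reactants: 10 methyl 2-[(3R,5R)-5-{[(tert-butyldiphenylsilyl)oxy]methyl}-3,5-dimethyl-1,2-dioxolan-3-yl]acetate
Product: 11 methyl 2-[(3R,5R)-5-(hydroxymethyl)-3,5-dimethyl-1,2-dioxolan-3-yl]acetate
Conditions: HF·pyridine, THF–pyridine, 0 °C → rt
Reagents that add atoms: none
Why: Fluoride-mediated desilylation in a non-basic medium, so that the β-peroxy ester never meets a strong base; the trans relation of the two arms rules out lactonisation and both stereocentres stay untouched.

Step 7
Reactants: 11 methyl 2-[(3R,5R)-5-(hydroxymethyl)-3,5-dimethyl-1,2-dioxolan-3-yl]acetate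
Product: 12 methyl 2-[(3R,5R)-5-formyl-3,5-dimethyl-1,2-dioxolan-3-yl]acetate
Conditions: Dess–Martin periodinane, CH2Cl2, 0 °C → rt
Reagents that add atoms: none
Why: Dess–Martin oxidation is a mild, non-reducing oxidation that leaves the O–O bond intact, and the aldehyde formed has no α-hydrogen, so it can neither enolise nor eliminate.

Step 8
Reactants: 12 methyl 2-[(3R,5R)-5-formyl-3,5-dimethyl-1,2-dioxolan-3-yl]acetate; 13 (4-carboxybutyl)triphenylphosphonium bromide
Product: 14 methyl 2-[(3R,5R)-5-[(1Z)-5-carboxypent-1-en-1-yl]-3,5-dimethyl-1,2-dioxolan-3-yl]acetate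
Conditions: 13 (2.0 equiv), NaHMDS (3.9 equiv), THF, 0 °C; then 12, −78 → 0 °C; 1 M HCl to pH 4
Reagents that add atoms: none
Why: Wittig olefination with a non-stabilised carboxylate ylide, made with a slight deficit of base so that no amide base is left to deprotonate the ester; the alkene should be mainly Z, which is irrelevant because it is saturated in step 9.

Step 9
Reactants: 14 methyl 2-[(3R,5R)-5-[(1Z)-5-carboxypent-1-en-1-yl]-3,5-dimethyl-1,2-dioxolan-3-yl]acetate
Product: 15 methyl 2-[(3R,5S)-5-(5-carboxypentyl)-3,5-dimethyl-1,2-dioxolan-3-yl]acetate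
Conditions: KO2C–N=N–CO2K (excess, portionwise), AcOH, MeOH–CH2Cl2, 0 °C → rt
Reagents that add atoms: none
Why: Diimide reduction transfers H2 to the C=C bond in a concerted way and is the standard method for saturating alkenes without cleaving a peroxide (the C5 descriptor changes to S through CIP priorities only).

Step 10
Reactants: 15 methyl 2-[(3R,5S)-5-(5-carboxypentyl)-3,5-dimethyl-1,2-dioxolan-3-yl]acetate; 16 6-phenylhexanoic acid
Product: 17 methyl 2-[(3R,5S)-3,5-dimethyl-5-(10-phenyldecyl)-1,2-dioxolan-3-yl]acetate
Conditions: 16 (8 equiv), KOH (5 mol % of total acid), MeOH, smooth Pt anode, 0.2–0.25 A cm−2, Pt cathode behind a glass frit (catholyte: 16, KOH, MeOH), 10–20 °C, constant current, stopped while still weakly acidic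
Reagents that add atoms: none
Why: Mixed Kolbe electrolysis: the carboxylates of 15 and 16 are each oxidised by one electron at the platinum anode, lose CO2 and give the 5-(dioxolan-5-yl)pentyl and the 5-phenylpentyl radical, two nucleophilic primary radicals of like polarity that combine in the radical-rich layer at the electrode to make the C5'–C6' bond and with it the complete carbon skeleton at its final oxidation level, with nothing left to remove. The closest known reaction type is the mixed Kolbe coupling of ω-functionalised alkanoic acids (half-esters, keto acids, halo acids, alkenoic acids) with an excess of a cheap co-acid to build long unbranched chains. No ring is closed and no stereocentre is formed; the quaternary centres C5 and C3 lie five and seven bonds from the radical carbon and are not touched. The step needs (i) oxidation of carboxylate in preference to the O–O bond, the ester and the arene, (ii) radical coupling in preference to further oxidation to the cation and (iii) hetero- over homo-coupling. Point (i) is secured by the substrate itself, since a dialkyl peroxide with two fully substituted carbons has no oxidisable C–H next to oxygen and is attacked only by reductants, which the frit around the cathode keeps away, while the acetic acid arm, whose β-peroxy radical would fragment, is masked as the methyl ester (degenerate towards methanol and methoxide); point (ii) is secured by the unbranched, unstabilised primary radicals (five CH2 groups from both the ring oxygens and the phenyl ring), the smooth Pt anode, the high current density and the weakly acidic medium. Point (iii) is handled by the eightfold excess of 16, after which the hydrocarbon homodimer, the unreacted acids and the monoester product should differ enough in polarity for simple chromatography.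

Step 11
Reactants: 17 methyl 2-[(3R,5S)-3,5-dimethyl-5-(10-phenyldecyl)-1,2-dioxolan-3-yl]acetate
Product: 18 andavadoic acid, 2-[(3R,5S)-3,5-dimethyl-5-(10-phenyldecyl)-1,2-dioxolan-3-yl]acetic acid
Conditions: LiOH, THF–H2O, 0 °C → rt; then 1 M HCl
Reagents that add atoms: lithium hydroxide, [Li+].[OH-]
Why: Saponification of the methyl ester; C3 and C5 carry no hydrogen, so a Kornblum–DeLaMare-type fragmentation is impossible, and aqueous hydroxide at or below room temperature should not enolise the ester, so both stereocentres are kept.

## Compound list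

1 | (R)-2-methylglycidol, [(2R)-2-methyloxiran-2-yl]methanol | C[C@@]1(CO)CO1 | starting material
2 | [(2S)-2-methyloxiran-2-yl]methyl 4-methylbenzenesulfonate | C[C@@]1(COS(=O)(=O)c2ccc(C)cc2)CO1 | intermediate
3 | isopropenylmagnesium bromide | CC(=C)[Mg]Br | starting material
4 | (2S)-2-hydroxy-2,4-dimethylpent-4-en-1-yl 4-methylbenzenesulfonate | C[C@@](O)(COS(=O)(=O)c1ccc(C)cc1)CC(C)=C | intermediate
5 | (2S)-2-methyl-2-(2-methylprop-2-en-1-yl)oxirane | C[C@@]1(CO1)CC(C)=C | intermediate
6 | (2S)-2-(2-hydroperoxy-2-methoxypropyl)-2-methyloxirane (both ketal epimers) | C[C@@]1(CO1)CC(C)(OC)OO | intermediate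
7 | [(5R)-3-methoxy-3,5-dimethyl-1,2-dioxolan-5-yl]methanol (both C3 epimers) | C[C@]1(CO)CC(C)(OC)OO1 | intermediate
8 | tert-butyl{[(5R)-3-methoxy-3,5-dimethyl-1,2-dioxolan-5-yl]methoxy}diphenylsilane (both C3 epimers) | C[C@]1(CO[Si](c2ccccc2)(c2ccccc2)C(C)(C)C)CC(C)(OC)OO1 | intermediate
9 | 1-(tert-butyldimethylsilyloxy)-1-methoxyethene | C=C(OC)O[Si](C)(C)C(C)(C)C | starting material
10 | methyl 2-[(3R,5R)-5-{[(tert-butyldiphenylsilyl)oxy]methyl}-3,5-dimethyl-1,2-dioxolan-3-yl]acetate | C[C@]1(CO[Si](c2ccccc2)(c2ccccc2)C(C)(C)C)C[C@](C)(CC(=O)OC)OO1 | intermediate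
11 | methyl 2-[(3R,5R)-5-(hydroxymethyl)-3,5-dimethyl-1,2-dioxolan-3-yl]acetate | C[C@]1(CO)C[C@](C)(CC(=O)OC)OO1 | intermediate
12 | methyl 2-[(3R,5R)-5-formyl-3,5-dimethyl-1,2-dioxolan-3-yl]acetate | C[C@]1(C=O)C[C@](C)(CC(=O)OC)OO1 | intermediate
13 | (4-carboxybutyl)triphenylphosphonium bromide | OC(=O)CCCC[P+](c1ccccc1)(c1ccccc1)c1ccccc1.[Br-] | starting material
14 | methyl 2-[(3R,5R)-5-[(1Z)-5-carboxypent-1-en-1-yl]-3,5-dimethyl-1,2-dioxolan-3-yl]acetate | C[C@]1(/C=C\CCCC(=O)O)C[C@](C)(CC(=O)OC)OO1 | intermediate
15 | methyl 2-[(3R,5S)-5-(5-carboxypentyl)-3,5-dimethyl-1,2-dioxolan-3-yl]acetate | C[C@]1(CCCCCC(=O)O)C[C@](C)(CC(=O)OC)OO1 | intermediate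
16 | 6-phenylhexanoic acid | OC(=O)CCCCCc1ccccc1 | starting material
17 | methyl 2-[(3R,5S)-3,5-dimethyl-5-(10-phenyldecyl)-1,2-dioxolan-3-yl]acetate | C[C@]1(CCCCCCCCCCc2ccccc2)C[C@](C)(CC(=O)OC)OO1 | intermediate
18 | andavadoic acid, 2-[(3R,5S)-3,5-dimethyl-5-(10-phenyldecyl)-1,2-dioxolan-3-yl]acetic acid | C[C@]1(CCCCCCCCCCc2ccccc2)C[C@](C)(CC(=O)O)OO1 | target

## Step count and risks

Total step count: 11. Longest linear sequence: 11 steps (1 → 18). Compounds 3, 9, 13 and 16 are bought.

The three steps most likely to fail:

**Step 10.**
- What may go wrong: reductive cleavage of the O–O bond by leakage to the cathode. Over-oxidation of the primary radical to the cation (Hofer–Moest pathway). Passivation of the anode through oxidation of the arene. Loss of the valuable acid to homocoupling.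
- Fallback: it sets out from 12 and comes back at 17. It makes the same C5'–C6' linkage by alkene metathesis instead of radical coupling.
- Aldehyde 12 undergoes a Wittig reaction with the ylide of commercial (pent-4-en-1-yl)triphenylphosphonium bromide. This should give the diene methyl 2-[(3R,5R)-5-[(1Z)-hexa-1,5-dien-1-yl]-3,5-dimethyl-1,2-dioxolan-3-yl]acetate F1.
- Cross-metathesis of its terminal alkene with an excess of commercial 6-phenylhex-1-ene (second-generation Hoveyda–Grubbs catalyst, CH2Cl2, 40 °C) follows. The internal Z-alkene next to the quaternary C5 is too hindered to take part. The product should be methyl 2-[(3R,5R)-3,5-dimethyl-5-[(1Z,5E)-10-phenyldeca-1,5-dien-1-yl]-1,2-dioxolan-3-yl]acetate F2.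
- Exhaustive diimide reduction of both double bonds then gives 17.

**Step 5.**
- What may go wrong: poor facial selectivity at the planar peroxycarbenium ion, because the silyl group can rotate away from the ring. Lewis-acid-induced heterolysis of the O–O bond.
- Fallback: it sets out from 8 and comes back at 10. It replaces substrate control by auxiliary control.
- The chlorotitanium enolate of (S)-N-acetyl-4-isopropyl-1,3-thiazolidine-2-thione (TiCl4, i-Pr2NEt, CH2Cl2) is added to the cation released from 8 with SnCl4 at −78 °C. The antipode of the auxiliary is equally available should it prove to be the matched one.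
- This should give 1-[(4S)-4-isopropyl-2-thioxo-1,3-thiazolidin-3-yl]-2-[(3R,5R)-5-{[(tert-butyldiphenylsilyl)oxy]methyl}-3,5-dimethyl-1,2-dioxolan-3-yl]ethan-1-one F3. Its yellow diastereomers are easy to separate.
- Mild methanolysis (MeOH, imidazole) releases the auxiliary and gives 10.

**Step 3.**
- What may go wrong: Criegee fragmentation in the wrong sense. 6-endo opening at the epoxide CH2. Loss of stereochemical fidelity through an SN1-like opening. Meinwald-type rearrangement of the epoxide under acid.
- Fallback: it sets out from 5 and comes back at 7. It makes the stereodefining C5–O bond first and intermolecularly, with H2O2 as the peroxide source.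
- Phosphomolybdic-acid-catalysed perhydrolysis of 5 with ethereal H2O2 opens the epoxide at the tertiary carbon with inversion. The product should be (2R)-2-hydroperoxy-2,4-dimethylpent-4-en-1-ol F4.
- Ozonolysis of F4 in CH2Cl2–MeOH gives (2R)-2,4-dihydroperoxy-4-methoxy-2-methylpentan-1-ol F5.
- Acid-catalysed transperoxyketalisation (PPTS, MeOH) closes the dioxolane to give 7.

## Further compounds

F1 | step 10 | methyl 2-[(3R,5R)-5-[(1Z)-hexa-1,5-dien-1-yl]-3,5-dimethyl-1,2-dioxolan-3-yl]acetate | C[C@]1(/C=C\CCC=C)C[C@](C)(CC(=O)OC)OO1
F2 | step 10 | methyl 2-[(3R,5R)-3,5-dimethyl-5-[(1Z,5E)-10-phenyldeca-1,5-dien-1-yl]-1,2-dioxolan-3-yl]acetate | C[C@]1(/C=C\CC/C=C/CCCCc2ccccc2)C[C@](C)(CC(=O)OC)OO1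
F3 | step 5 | 1-[(4S)-4-isopropyl-2-thioxo-1,3-thiazolidin-3-yl]-2-[(3R,5R)-5-{[(tert-butyldiphenylsilyl)oxy]methyl}-3,5-dimethyl-1,2-dioxolan-3-yl]ethan-1-one | C[C@]1(CO[Si](c2ccccc2)(c2ccccc2)C(C)(C)C)C[C@](C)(CC(=O)N2[C@@H](C(C)C)CSC2=S)OO1
F4 | step 3 | (2R)-2-hydroperoxy-2,4-dimethylpent-4-en-1-ol | C[C@](OO)(CO)CC(C)=C
F5 | step 3 | (2R)-2,4-dihydroperoxy-4-methoxy-2-methylpentan-1-ol (both ketal epimers) | C[C@](OO)(CO)CC(C)(OC)OO
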